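The lactone ring is disconnected at C4–C4a and C1–C8a, which turns the hydroquinone ring into 3,6-bis(benzyloxy)benzyne, C3–C4 into a terminal alkyne and C1 into carbon dioxide. The 5,8-dioxygenated benzene ring has a mirror plane bisecting the C4a–C8a and C6–C7 bonds, so both aryne carbons are equivalent and regiochemistry cannot go wrong. A copper-catalysed three-component coupling of an ortho-silylaryl triflate, an (R)-silyloxyheptyne and CO2 builds the isocoumarin in one operation. Enantioselective hydrogenation then sets C3; esterification with O-benzyl (R)-mevalonic acid and one global hydrogenolysis finish the synthesis.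

Key step: step 7

Remark: compounds 1, 10, 11, 16 and 22 are taken as purchasable.

Step 1
Reactants: 1 2,5-bis(benzyloxy)benzaldehyde
Product: 3 2,5-bis(benzyloxy)phenol, via 2,5-bis(benzyloxy)phenyl formate 2 (not isolated)
Conditions: mCPBA, CH2Cl2, 0 °C → rt; aq. NaHCO3 wash; then K2CO3 (cat.), MeOH, rt
Reagents that add atoms: mCPBA, O=C(OO)c1cccc(Cl)c1
Why: Baeyer–Villiger (Dakin-type) oxidation, in which the electron-rich aryl group migrates in the Criegee intermediate and the resulting formate is removed by methanolysis.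

Step 2
Reactants: 3 2,5-bis(benzyloxy)phenol
Product: 4 2,5-bis(benzyloxy)phenyl N-isopropylcarbamate
Conditions: i-PrNCO, Et3N (cat.), CH2Cl2, rt
Reagents that add atoms: isopropyl isocyanate, CC(C)N=C=O
Why: Base-catalysed addition of the phenol to the isocyanate (carbamoylation) installs the directing group for ortho-metalation.

Step 3
Reactants: 4 2,5-bis(benzyloxy)phenyl N-isopropylcarbamate
Product: 7 3,6-bis(benzyloxy)-2-(trimethylsilyl)phenyl N-isopropylcarbamate, via N-silyl carbamate 5 (not isolated), via N-silyl C-silyl carbamate 6 (not isolated)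
Conditions: TMSOTf, TMEDA, Et2O, 0 °C → rt; n-BuLi (2 equiv), TMEDA, −78 °C; TMSCl, −78 °C → rt; aq. NaHSO4
Reagents that add atoms: chlorotrimethylsilane, C[Si](C)(C)Cl
Why: Directed ortho-metalation with in situ N-silyl protection (Hoppe–Snieckus type) should lithiate the only C–H flanked by the carbamate and a benzyloxy group, the low temperature disfavouring benzylic lithiation, and the N-silyl group is lost on work-up.

Step 4
Reactants: 7 3,6-bis(benzyloxy)-2-(trimethylsilyl)phenyl N-isopropylcarbamate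
Product: 9 3,6-bis(benzyloxy)-2-(trimethylsilyl)phenyl trifluoromethanesulfonate, via 3,6-bis(benzyloxy)-2-(trimethylsilyl)phenol 8 (not isolated)
Conditions: DBU, Et2NH, MeCN, 40 °C; then PhNTf2, rt
Reagents that add atoms: N-phenylbis(trifluoromethanesulfonimide), O=S(=O)(N(c1ccccc1)S(=O)(=O)C(F)(F)F)C(F)(F)F
Why: E1cB cleavage of the N-H carbamate (the isocyanate is scavenged by Et2NH) frees the phenoxide, which is O-triflated in the same pot without loss of the aryl silane.

Step 5
Reactants: 10 (R)-propylene oxide; 11 (4-bromobut-1-yn-1-yl)trimethylsilane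
Product: 13 (2R)-7-(trimethylsilyl)hept-6-yn-2-ol, via [4-(trimethylsilyl)but-3-yn-1-yl]magnesium bromide 12 (not isolated)
Conditions: Mg, THF, rt; CuI (10 mol %), 10, THF, −30 °C → 0 °C; aqueous work-up
Reagents that add atoms: none
Why: Copper-catalysed SN2 opening of the epoxide by the Grignard reagent at the unsubstituted carbon leaves the chiral-pool carbinol centre untouched, so the R configuration is carried over.

Step 6
Reactants: 13 (2R)-7-(trimethylsilyl)hept-6-yn-2-ol
Product: 15 tert-butyl[(2R)-hept-6-yn-2-yloxy]dimethylsilane, via silyl ether of the silylalkyne 14 (not isolated)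
Conditions: TBSCl, imidazole, DMF, rt; then K2CO3, MeOH, rt
Reagents that add atoms: tert-butyldimethylsilyl chloride, CC(C)(C)[Si](C)(C)Cl
Why: Silyl ether formation followed by base-mediated protodesilylation of the alkynylsilane, which the secondary silyl ether survives.

Step 7
Reactants: 9 3,6-bis(benzyloxy)-2-(trimethylsilyl)phenyl trifluoromethanesulfonate; 15 tert-butyl[(2R)-hept-6-yn-2-yloxy]dimethylsilane; 16 carbon dioxide
Product: 19 5,8-bis(benzyloxy)-3-[(4R)-4-(tert-butyldimethylsilyloxy)pentyl]-1H-isochromen-1-one, via 3,6-bis(benzyloxy)benzyne 17 (not isolated), via cesium 2-alkynylbenzoate 18 (not isolated)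
Conditions: chloro[1,3-bis(2,6-diisopropylphenyl)imidazol-2-ylidene]copper (10 mol %), CsF (3 equiv), Cs2CO3, CO2 (1 atm), dry MeCN, 80 °C
Reagents that add atoms: none
Why: Fluoride-triggered 1,2-elimination of 9 releases aryne 17; the NHC-copper acetylide formed from 15 and Cs2CO3 adds across the strained triple bond (C4–C4a bond), the resulting ortho-alkynyl aryl copper inserts CO2 (C1–C8a bond) to give carboxylate 18, and copper-activated attack of the carboxylate oxygen on the alkyne followed by protodemetalation gives 19. The closest known reaction type is the NHC-copper-catalysed three-component coupling of arynes, terminal alkynes and CO2 to isocoumarins. The lactone ring closes in the 6-endo-dig mode, the oxygen attacking the alkyl-bearing alkyne carbon that becomes C3. No stereocenter is formed, and the carbinol centre of the side chain is remote from every reacting site. Regiochemistry of the aryne addition is not an issue because the two aryne carbons of 17 are equivalent by symmetry; the step needs CO2 capture to outrun protonation of the aryl copper (dry medium, CO2 atmosphere, carbonate as the only base) and 6-endo to beat 5-exo closure, which the alkyl substituent on the alkyne and the NHC-copper catalyst should favour.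

Step 8
Reactants: 19 5,8-bis(benzyloxy)-3-[(4R)-4-(tert-butyldimethylsilyloxy)pentyl]-1H-isochromen-1-one
Product: 20 (3R)-5,8-bis(benzyloxy)-3-[(4R)-4-(tert-butyldimethylsilyloxy)pentyl]-3,4-dihydro-1H-isochromen-1-one
Conditions: Ru(2-methylallyl)2(1,5-cyclooctadiene) (5 mol %), 1,3-bis[1-(naphthalen-1-yl)ethyl]-4,5-dihydroimidazolium tetrafluoroborate and 1,2-diphenylethane-1,2-diamine (each a single enantiomer, chosen for 3R), KOt-Bu, H2 (50 bar), toluene, 25 °C
Reagents that add atoms: none
Why: Ruthenium NHC-diamine-catalysed enantioselective hydrogenation of the isocoumarin C3=C4 bond, in which the chiral ligand pair selects the face of the enol-lactone double bond and so sets C3 as R under catalyst control, the remote side-chain centre exerting no bias.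

Step 9
Reactants: 20 (3R)-5,8-bis(benzyloxy)-3-[(4R)-4-(tert-butyldimethylsilyloxy)pentyl]-3,4-dihydro-1H-isochromen-1-one
Product: 21 (3R)-5,8-bis(benzyloxy)-3-[(4R)-4-hydroxypentyl]-3,4-dihydro-1H-isochromen-1-one
Conditions: HF·pyridine, pyridine, THF, 0 °C → rt
Reagents that add atoms: none
Why: Fluoride-mediated cleavage of the silyl ether under buffered conditions that leave the lactone and the benzyl ethers intact.

Step 10
Reactants: 22 (R)-mevalonolactone
Product: 25 (3R)-5-(benzyloxy)-3-hydroxy-3-methylpentanoic acid, via sodium (R)-mevalonate 23 (not isolated), via benzyl ester benzyl ether 24 (not isolated)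
Conditions: NaOH (1.0 equiv), MeOH/H2O, rt, evaporate; NaH (1.1 equiv), BnBr (2.2 equiv), Bu4NI (cat.), DMF, 0 °C → rt; then LiOH, THF/H2O, rt; HCl to pH 3, 0 °C
Reagents that add atoms: sodium hydroxide, [Na+].[OH-]; benzyl bromide, BrCc1ccccc1
Why: Lactone saponification, Williamson benzylation of the primary alkoxide and the carboxylate (the hindered tertiary hydroxyl should stay free) and ester saponification give the acid, which cannot relactonize, with the quaternary carbinol centre untouched.

Step 11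
Reactants: 21 (3R)-5,8-bis(benzyloxy)-3-[(4R)-4-hydroxypentyl]-3,4-dihydro-1H-isochromen-1-one; 25 (3R)-5-(benzyloxy)-3-hydroxy-3-methylpentanoic acid
Product: 26 (2R)-5-[(3R)-5,8-bis(benzyloxy)-1-oxo-3,4-dihydro-1H-isochromen-3-yl]pentan-2-yl (3R)-5-(benzyloxy)-3-hydroxy-3-methylpentanoate
Conditions: N,N'-diisopropylcarbodiimide, DMAP (cat.), CH2Cl2, 0 °C → rt
Reagents that add atoms: none
Why: Steglich esterification acylates the secondary alcohol with retention (its C–O bond is not broken), while the tertiary hydroxyl of the acid is too hindered to compete.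

Step 12
Reactants: 26 (2R)-5-[(3R)-5,8-bis(benzyloxy)-1-oxo-3,4-dihydro-1H-isochromen-3-yl]pentan-2-yl (3R)-5-(benzyloxy)-3-hydroxy-3-methylpentanoate
Product: 27 (2R)-5-[(3R)-5,8-dihydroxy-1-oxo-3,4-dihydro-1H-isochromen-3-yl]pentan-2-yl (3R)-3,5-dihydroxy-3-methylpentanoate
Conditions: H2 (1 atm), Pd/C, EtOAc, rt; work-up under argon
Reagents that add atoms: none
Why: Neutral hydrogenolysis of the two aryl benzyl ethers and the alkyl benzyl ether should release the hydroquinone and the primary alcohol without acid or base that could lactonize the mevalonate ester.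

Compound list
1 | 2,5-bis(benzyloxy)benzaldehyde | O=Cc1cc(OCc2ccccc2)ccc1OCc1ccccc1 | starting material
2 | 2,5-bis(benzyloxy)phenyl formate | O=COc1cc(OCc2ccccc2)ccc1OCc1ccccc1 | intermediate
3 | 2,5-bis(benzyloxy)phenol | Oc1cc(OCc2ccccc2)ccc1OCc1ccccc1 | intermediate
4 | 2,5-bis(benzyloxy)phenyl N-isopropylcarbamate | CC(C)NC(=O)Oc1cc(OCc2ccccc2)ccc1OCc1ccccc1 | intermediate
5 | 2,5-bis(benzyloxy)phenyl N-isopropyl-N-(trimethylsilyl)carbamate | CC(C)N([Si](C)(C)C)C(=O)Oc1cc(OCc2ccccc2)ccc1OCc1ccccc1 | intermediate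
6 | 3,6-bis(benzyloxy)-2-(trimethylsilyl)phenyl N-isopropyl-N-(trimethylsilyl)carbamate | CC(C)N([Si](C)(C)C)C(=O)Oc1c([Si](C)(C)C)c(OCc2ccccc2)ccc1OCc1ccccc1 | intermediate
7 | 3,6-bis(benzyloxy)-2-(trimethylsilyl)phenyl N-isopropylcarbamate | CC(C)NC(=O)Oc1c([Si](C)(C)C)c(OCc2ccccc2)ccc1OCc1ccccc1 | intermediate
8 | 3,6-bis(benzyloxy)-2-(trimethylsilyl)phenol | Oc1c([Si](C)(C)C)c(OCc2ccccc2)ccc1OCc1ccccc1 | intermediate
9 | 3,6-bis(benzyloxy)-2-(trimethylsilyl)phenyl trifluoromethanesulfonate | FC(F)(F)S(=O)(=O)Oc1c([Si](C)(C)C)c(OCc2ccccc2)ccc1OCc1ccccc1 | intermediate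
10 | (R)-propylene oxide | C[C@@H]1CO1 | starting material
11 | (4-bromobut-1-yn-1-yl)trimethylsilane | BrCCC#C[Si](C)(C)C | starting material
12 | [4-(trimethylsilyl)but-3-yn-1-yl]magnesium bromide | C[Si](C)(C)C#CCC[Mg]Br | intermediate
13 | (2R)-7-(trimethylsilyl)hept-6-yn-2-ol | C[C@@H](O)CCCC#C[Si](C)(C)C | intermediate
14 | tert-butyldimethyl{[(2R)-7-(trimethylsilyl)hept-6-yn-2-yl]oxy}silane | C[C@@H](O[Si](C)(C)C(C)(C)C)CCCC#C[Si](C)(C)C | intermediate
15 | tert-butyl[(2R)-hept-6-yn-2-yloxy]dimethylsilane | C[C@@H](O[Si](C)(C)C(C)(C)C)CCCC#C | intermediate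
16 | carbon dioxide | O=C=O | starting material
17 | 3,6-bis(benzyloxy)benzyne | C1(OCc2ccccc2)=CC=C(OCc2ccccc2)C#C1 | intermediate
18 | cesium 3,6-bis(benzyloxy)-2-[(6R)-6-(tert-butyldimethylsilyloxy)hept-1-yn-1-yl]benzoate | C[C@@H](O[Si](C)(C)C(C)(C)C)CCCC#Cc1c(OCc2ccccc2)ccc(OCc2ccccc2)c1C(=O)[O-].[Cs+] | intermediate
19 | 5,8-bis(benzyloxy)-3-[(4R)-4-(tert-butyldimethylsilyloxy)pentyl]-1H-isochromen-1-one | C[C@@H](O[Si](C)(C)C(C)(C)C)CCCC1=Cc2c(OCc3ccccc3)ccc(OCc3ccccc3)c2C(=O)O1 | intermediate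
20 | (3R)-5,8-bis(benzyloxy)-3-[(4R)-4-(tert-butyldimethylsilyloxy)pentyl]-3,4-dihydro-1H-isochromen-1-one | C[C@@H](O[Si](C)(C)C(C)(C)C)CCC[C@@H]1Cc2c(OCc3ccccc3)ccc(OCc3ccccc3)c2C(=O)O1 | intermediate
21 | (3R)-5,8-bis(benzyloxy)-3-[(4R)-4-hydroxypentyl]-3,4-dihydro-1H-isochromen-1-one | C[C@@H](O)CCC[C@@H]1Cc2c(OCc3ccccc3)ccc(OCc3ccccc3)c2C(=O)O1 | intermediate
22 | (R)-mevalonolactone | O=C1C[C@](C)(O)CCO1 | starting material
23 | sodium (3R)-3,5-dihydroxy-3-methylpentanoate | [Na+].[O-]C(=O)C[C@](C)(O)CCO | intermediate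
24 | benzyl (3R)-5-(benzyloxy)-3-hydroxy-3-methylpentanoate | O=C(OCc1ccccc1)C[C@](C)(O)CCOCc1ccccc1 | intermediate
25 | (3R)-5-(benzyloxy)-3-hydroxy-3-methylpentanoic acid | OC(=O)C[C@](C)(O)CCOCc1ccccc1 | intermediate
26 | (2R)-5-[(3R)-5,8-bis(benzyloxy)-1-oxo-3,4-dihydro-1H-isochromen-3-yl]pentan-2-yl (3R)-5-(benzyloxy)-3-hydroxy-3-methylpentanoate | C[C@@H](OC(=O)C[C@](C)(O)CCOCc1ccccc1)CCC[C@@H]1Cc2c(OCc3ccccc3)ccc(OCc3ccccc3)c2C(=O)O1 | intermediate
27 | (2R)-5-[(3R)-5,8-dihydroxy-1-oxo-3,4-dihydro-1H-isochromen-3-yl]pentan-2-yl (3R)-3,5-dihydroxy-3-methylpentanoate | C[C@H](CCC[C@@H]1Cc2c(O)ccc(O)c2C(=O)O1)OC(=O)C[C@](C)(O)CCO | target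

Total steps: 12. Longest linear sequence: 9 steps (steps 1, 2, 3, 4, 7, 8, 9, 11, 12).

Steps most likely to fail

Step 7. The copper carboxylate may close in the 5-exo-dig mode to an alkylidene phthalide, or the ortho-alkynyl aryl copper may be protonated before it takes up CO2. The fallback sets out from 1 and 15 and comes back at 19. Pinnick oxidation of 1 (NaClO2, NaH2PO4, 2-methyl-2-butene, t-BuOH/H2O) should give 2,5-bis(benzyloxy)benzoic acid F1. Carboxylate-directed ortho-lithiation at the position flanked by the carboxylate and a benzyloxy group (s-BuLi, TMEDA, THF, −78 °C), then an I2 quench, should give 3,6-bis(benzyloxy)-2-iodobenzoic acid F2. Coupling of F2 with 15 under Pd(PPh3)4, ZnCl2 and Et3N in DMF (Sonogashira-type alkynylation with in situ 6-endo lactonization) should then deliver 19.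

Step 8. Facial selectivity at the trisubstituted enol-lactone double bond may be poor, or turnover slow because the C5 benzyloxy group crowds C4. The fallback sets out from 19 and comes back at 20. Saponification of 19 (KOH, THF/H2O) opens the enol lactone to 3,6-bis(benzyloxy)-2-[(6R)-6-(tert-butyldimethylsilyloxy)-2-oxoheptyl]benzoic acid F3. Enzymatic reduction of the ketone with a ketoreductase selected from a commercial panel for the R carbinol (NADP+, glucose, glucose dehydrogenase, phosphate buffer pH 7, DMSO cosolvent) should give 3,6-bis(benzyloxy)-2-[(2R,6R)-6-(tert-butyldimethylsilyloxy)-2-hydroxyheptyl]benzoic acid F4. F4 should lactonize to 20 on mild acidification.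

Step 10. The tertiary alkoxide may be benzylated in competition, or the β-hydroxy ester intermediate may fragment by retro-aldol cleavage under the basic alkylation conditions. The fallback sets out from 22 and comes back at 27. 22 is opened with NaOH to 23 as before, and silylation of 23 (TBSCl, imidazole, DMF) should give tert-butyldimethylsilyl (3R)-5-(tert-butyldimethylsilyloxy)-3-hydroxy-3-methylpentanoate F5. K2CO3 in MeOH/THF/H2O should cleave only the silyl ester to (3R)-5-(tert-butyldimethylsilyloxy)-3-hydroxy-3-methylpentanoic acid F6. Esterification of 21 with F6 (N,N'-diisopropylcarbodiimide, DMAP) should give (2R)-5-[(3R)-5,8-bis(benzyloxy)-1-oxo-3,4-dihydro-1H-isochromen-3-yl]pentan-2-yl (3R)-5-(tert-butyldimethylsilyloxy)-3-hydroxy-3-methylpentanoate F7. HF·pyridine buffered with pyridine at 0 °C should remove the primary silyl ether to give (2R)-5-[(3R)-5,8-bis(benzyloxy)-1-oxo-3,4-dihydro-1H-isochromen-3-yl]pentan-2-yl (3R)-3,5-dihydroxy-3-methylpentanoate F8. Hydrogenolysis of the two benzyl ethers of F8 (H2, Pd/C, EtOAc) should then give 27.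

Further compounds
F1 | step 7 | 2,5-bis(benzyloxy)benzoic acid | OC(=O)c1cc(OCc2ccccc2)ccc1OCc1ccccc1
F2 | step 7 | 3,6-bis(benzyloxy)-2-iodobenzoic acid | OC(=O)c1c(I)c(OCc2ccccc2)ccc1OCc1ccccc1
F3 | step 8 | 3,6-bis(benzyloxy)-2-[(6R)-6-(tert-butyldimethylsilyloxy)-2-oxoheptyl]benzoic acid | C[C@@H](O[Si](C)(C)C(C)(C)C)CCCC(=O)Cc1c(OCc2ccccc2)ccc(OCc2ccccc2)c1C(O)=O
F4 | step 8 | 3,6-bis(benzyloxy)-2-[(2R,6R)-6-(tert-butyldimethylsilyloxy)-2-hydroxyheptyl]benzoic acid | C[C@@H](O[Si](C)(C)C(C)(C)C)CCC[C@@H](O)Cc1c(OCc2ccccc2)ccc(OCc2ccccc2)c1C(O)=O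
F5 | step 10 | tert-butyldimethylsilyl (3R)-5-(tert-butyldimethylsilyloxy)-3-hydroxy-3-methylpentanoate | CC(C)(C)[Si](C)(C)OC(=O)C[C@](C)(O)CCO[Si](C)(C)C(C)(C)C
F6 | step 10 | (3R)-5-(tert-butyldimethylsilyloxy)-3-hydroxy-3-methylpentanoic acid | OC(=O)C[C@](C)(O)CCO[Si](C)(C)C(C)(C)C
F7 | step 10 | (2R)-5-[(3R)-5,8-bis(benzyloxy)-1-oxo-3,4-dihydro-1H-isochromen-3-yl]pentan-2-yl (3R)-5-(tert-butyldimethylsilyloxy)-3-hydroxy-3-methylpentanoate | C[C@@H](OC(=O)C[C@](C)(O)CCO[Si](C)(C)C(C)(C)C)CCC[C@@H]1Cc2c(OCc3ccccc3)ccc(OCc3ccccc3)c2C(=O)O1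
F8 | step 10 | (2R)-5-[(3R)-5,8-bis(benzyloxy)-1-oxo-3,4-dihydro-1H-isochromen-3-yl]pentan-2-yl (3R)-3,5-dihydroxy-3-methylpentanoate | C[C@@H](OC(=O)C[C@](C)(O)CCO)CCC[C@@H]1Cc2c(OCc3ccccc3)ccc(OCc3ccccc3)c2C(=O)O1
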